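The ring is numbered C1 (C=O next to the methoxy carbon), C2 (OMe), C3 (Me), C4 (C=O), C5 (H), C6 (side chain). The endgame cuts are quinone ⇒ 1-methoxy-4-ethoxyarene (oxidative dealkylation), the angelate C–O bond (esterification), and the C6–C(=CH2) bond (Stille coupling of an aryl triflate with an (S)-2-stannyl allylic alcohol).
The core cut opens the arene at C5–C6 and at C3–C4. This frees C5(H)–C4(O) as ethoxyacetylene and leaves C6–C1–C2–C3 as a cyclobutenone whose extra ring bond C6–C3 is temporary (Danheiser benzannulation, driven by strain release).
The enabling feature is that the only unsubstituted ring carbon (C5–H) sits next to an oxygen-bearing carbon (C4), which is the signature of a terminal ynol ether. The other four contiguous ring carbons carry O (C1), OMe (C2) and Me (C3) as in a squarate-derived 4-alkoxy-3-methoxy-2-methylcyclobutenone, and its carbonyl carbon becomes C6, whose oxygen (the only free OH formed) is the triflate handle replaced by the side chain.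
Ring order: the four-membered ring is bought as dimethyl squarate, and it is opened as the six-membered ring, the only ring of the target, forms in the key step.
The single stereocentre comes from asymmetric transfer hydrogenation of an alkynyl ketone, and the (Z)-alkene of the ester is bought with angelic acid.

Key step: step 4

Remark: the stereocentre is read as (S) and the ester as the (Z)-2-methylbut-2-enoate (angelate). All four-membered-ring and cyclohexadienone intermediates that carry a stereocentre are racemic, which does no harm because these centres vanish on aromatisation.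

Step 1
Reactants: 1 dimethyl squarate
Product: 4 3-methoxy-4-methylcyclobut-3-ene-1,2-dione, via lithium alkoxide 2 (not isolated), via tertiary trifluoroacetate 3 (not isolated)
Conditions: MeLi, THF, −78 °C; then (CF3CO)2O, −78 °C to rt; H2O
Reagents that add atoms: methyllithium, [Li]C; water, O
Why: 1,2-addition of the organolithium to one of the two equivalent carbonyl groups, O-trifluoroacetylation, methoxy-assisted ionisation and hydrolysis of the oxocarbenium ion make up the standard squarate-to-alkylcyclobutenedione transposition, and no stereocentre survives it.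

Step 2
Reactants: 4 3-methoxy-4-methylcyclobut-3-ene-1,2-dione
Product: 5 rac-4-hydroxy-3-methoxy-2-methylcyclobut-2-en-1-one
Conditions: LiAlH(OtBu)3, THF, −78 to −20 °C; pH 7 buffer
Reagents that add atoms: none
Why: In this regioselective 1,2-hydride reduction the carbonyl bonded to the methyl-bearing alkene carbon is deactivated as a vinylogous ester, so the bulky aluminium hydride should attack only the carbonyl next to the methoxy-bearing carbon, and the new carbinol centre forms as a racemate that step 4 erases.

Step 3
Reactants: 5 rac-4-hydroxy-3-methoxy-2-methylcyclobut-2-en-1-one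
Product: 6 rac-3,4-dimethoxy-2-methylcyclobut-2-en-1-one
Conditions: MeI, Ag2O, 4 Å MS, CH2Cl2, rt, dark
Reagents that add atoms: iodomethane, CI
Why: Purdie O-methylation under nearly neutral conditions avoids acid-induced loss of methanol from the hydroxycyclobutenone and installs an ether that cannot migrate to the neighbouring phenol oxygen after step 4 and later leaves in the oxidative dealkylation.

Step 4
Reactants: 6 rac-3,4-dimethoxy-2-methylcyclobut-2-en-1-one; 7 ethoxyacetylene
Product: 12 5-ethoxy-2,3-dimethoxy-4-methylphenol, via vinylketene 8 (not isolated), via 4-vinylcyclobutenone 9 (not isolated), via dienylketene 10 (not isolated), via cyclohexa-2,4-dienone 11 (not isolated)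
Conditions: 7 (4 equiv, in portions), toluene, sealed tube, 105–110 °C
Reagents that add atoms: none
Why: Heat opens the strained ring of 6 by conrotatory 4π electrocyclic cleavage of its C(=O)–CH(OMe) bond, with the 4-methoxy group turning outward, and the vinylketene 8 so formed is trapped by the electron-rich alkyne 7 in a [2+2] cycloaddition to 9, whose own 4π opening gives dienylketene 10, so that HC≡C–OEt is in net terms inserted into the acyl–alkenyl bond of the cyclobutenone and the bonds C5–C6 and C3–C4 arise in one operation. The reaction type is the Danheiser benzannulation of a cyclobutenone with a heteroatom-substituted alkyne, paid for by the strain of two four-membered rings and by aromatisation, and every atom of both partners ends up in 12. The six-membered ring is closed by disrotatory 6π electrocyclisation of 10, in which the ketene carbon re-bonds to the methoxy-bearing diene terminus to give 11, and enolisation of 11 then gives the phenol; the transient four-membered ring of 9 is closed by the [2+2] step. No stereocentre is left in the product, and the racemic centres of 6, 9 and 11 vanish on the way. The selectivity that is needed is the orientation of the alkyne, and it is secured by the polarity of the two partners: the nucleophilic terminal CH of the ynol ether bonds to the electrophilic ketene carbonyl carbon and the ethoxy-bearing carbon to the methyl-bearing ketene carbon, which lays out H, OEt, Me, OMe and OMe around the ring in the order of the target. The former ring carbonyl appears as the only free hydroxyl group among four differentiated oxygen substituents and so marks C6 for the side chain.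

Step 5
Reactants: 12 5-ethoxy-2,3-dimethoxy-4-methylphenol
Product: 13 5-ethoxy-2,3-dimethoxy-4-methylphenyl trifluoromethanesulfonate
Conditions: Tf2O, pyridine, CH2Cl2, 0 °C
Reagents that add atoms: trifluoromethanesulfonic anhydride, O=S(=O)(C(F)(F)F)OS(=O)(=O)C(F)(F)F
Why: O-sulfonylation of the only free phenol turns the oxygen left behind by the ketene carbon into a leaving group for cross-coupling.

Step 6
Reactants: 14 4-methylpent-3-enoic acid
Product: 15 N-methoxy-N,4-dimethylpent-3-enamide
Conditions: MeNH(OMe)·HCl, EDC·HCl, Et3N, CH2Cl2, 0 °C to rt
Reagents that add atoms: N,O-dimethylhydroxylamine hydrochloride, CNOC.Cl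
Why: Carbodiimide amide coupling under mild conditions should give the Weinreb amide without moving the β,γ-double bond into conjugation.

Step 7
Reactants: 15 N-methoxy-N,4-dimethylpent-3-enamide; 16 trimethylsilylacetylene
Product: 18 6-methyl-1-(trimethylsilyl)hept-5-en-1-yn-3-one, via lithium trimethylsilylacetylide 17 (not isolated)
Conditions: 16, n-BuLi, THF, −78 °C; then 15, −78 to −20 °C; AcOH, −78 °C
Reagents that add atoms: none
Why: In this Weinreb ketone synthesis the acetylide adds only once because the chelated tetrahedral adduct persists until the cold acidic quench, which also keeps the β,γ-unsaturated ynone away from base.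

Step 8
Reactants: 18 6-methyl-1-(trimethylsilyl)hept-5-en-1-yn-3-one
Product: 19 (S)-6-methyl-1-(trimethylsilyl)hept-5-en-1-yn-3-ol
Conditions: Ru[(S,S)-TsNCH(Ph)CH(Ph)NH](p-cymene) (1 mol %), i-PrOH, rt
Reagents that add atoms: none
Why: In this Noyori asymmetric transfer hydrogenation of an alkynyl ketone the (S,S)-configured, base-free ruthenium amido complex tells the alkynyl π-substituent from the sp3 chain in its six-membered hydride/proton transfer and should deliver hydride to the face that gives the (S)-carbinol, leaving C≡C and C=C untouched.

Step 9
Reactants: 19 (S)-6-methyl-1-(trimethylsilyl)hept-5-en-1-yn-3-ol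
Product: 20 (S)-6-methylhept-5-en-1-yn-3-ol
Conditions: K2CO3 (cat.), MeOH, 0 °C to rt
Reagents that add atoms: none
Why: Base-catalysed methanolysis of the alkynyl C–Si bond (protodesilylation) frees the terminal alkyne and does not involve the carbinol stereocentre.

Step 10
Reactants: 20 (S)-6-methylhept-5-en-1-yn-3-ol
Product: 21 (S)-6-methyl-2-(tributylstannyl)hepta-1,5-dien-3-ol
Conditions: Bu3SnH, Mo(CO)3(CNtBu)3 (cat.), hydroquinone (cat.), THF, 55 °C
Reagents that add atoms: tributyltin hydride, CCCC[SnH](CCCC)CCCC
Why: In this molybdenum-catalysed syn-hydrostannation of a terminal propargylic alcohol the electron-withdrawing propargylic oxygen directs tin to the internal alkyne carbon, which should give the 1,1-disubstituted alkenylstannane while the trisubstituted alkene and the stereocentre stay untouched.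

Step 11
Reactants: 13 5-ethoxy-2,3-dimethoxy-4-methylphenyl trifluoromethanesulfonate; 21 (S)-6-methyl-2-(tributylstannyl)hepta-1,5-dien-3-ol
Product: 22 (S)-2-(5-ethoxy-2,3-dimethoxy-4-methylphenyl)-6-methylhepta-1,5-dien-3-ol
Conditions: Pd(PPh3)4 (cat.), CuCl, LiCl, DMSO, 60 °C
Reagents that add atoms: none
Why: Stille coupling accelerated by CuCl and LiCl is the established remedy for slow transmetalation and cine substitution of 1-substituted vinylstannanes with aryl triflates, and the hydroxyl group is left free because an allylic ester would be ionised by zerovalent palladium, so the stereocentre is not touched.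

Step 12
Reactants: 22 (S)-2-(5-ethoxy-2,3-dimethoxy-4-methylphenyl)-6-methylhepta-1,5-dien-3-ol; 23 angelic acid
Product: 25 (S)-2-(5-ethoxy-2,3-dimethoxy-4-methylphenyl)-6-methylhepta-1,5-dien-3-yl (Z)-2-methylbut-2-enoate, via mixed anhydride 24 (not isolated)
Conditions: 23, 2,4,6-trichlorobenzoyl chloride, Et3N, toluene, rt; then 22, 80 °C
Reagents that add atoms: none
Why: Yamaguchi-type mixed-anhydride esterification run without a nucleophilic catalyst avoids the reversible conjugate addition that turns angelates into tiglates, the alcohol attacks the less hindered angeloyl carbonyl, and the carbinol C–O bond is not broken, so (S) and (Z) are both retained.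

Step 13
Reactants: 25 (S)-2-(5-ethoxy-2,3-dimethoxy-4-methylphenyl)-6-methylhepta-1,5-dien-3-yl (Z)-2-methylbut-2-enoate
Product: 26 (S)-2-(5-methoxy-4-methyl-3,6-dioxocyclohexa-1,4-dien-1-yl)-6-methylhepta-1,5-dien-3-yl (Z)-2-methylbut-2-enoate (target)
Conditions: (NH4)2Ce(NO3)6, MeCN/H2O, 0 °C
Reagents that add atoms: water, O
Why: In this oxidative dealkylation of a 1,4-dialkoxybenzene by tetravalent cerium the trialkoxyarene is the most easily oxidised π-system, two one-electron oxidations with attack of water at the para-related ethoxy- and methoxy-bearing carbons release ethanol and methanol, and the para-quinone should form with the C2 methoxy group, the alkenes, the ester and the stereocentre unchanged.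

Compound list
1 | dimethyl squarate (3,4-dimethoxycyclobut-3-ene-1,2-dione) | COC1=C(OC)C(=O)C1=O | starting material
2 | lithium 2,3-dimethoxy-1-methyl-4-oxocyclobut-2-en-1-olate (racemic) | [Li+].[O-]C1(C)C(OC)=C(OC)C1=O | intermediate
3 | 2,3-dimethoxy-1-methyl-4-oxocyclobut-2-en-1-yl trifluoroacetate (racemic) | CC1(OC(=O)C(F)(F)F)C(OC)=C(OC)C1=O | intermediate
4 | 3-methoxy-4-methylcyclobut-3-ene-1,2-dione | CC1=C(OC)C(=O)C1=O | intermediate
5 | rac-4-hydroxy-3-methoxy-2-methylcyclobut-2-en-1-one | CC1=C(OC)C(O)C1=O | intermediate
6 | rac-3,4-dimethoxy-2-methylcyclobut-2-en-1-one | CC1=C(OC)C(OC)C1=O | intermediate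
7 | ethoxyacetylene (ethyl ethynyl ether) | C#COCC | starting material
8 | (Z)-3,4-dimethoxy-2-methylbuta-1,3-dien-1-one (vinylketene) | O=C=C(C)/C(OC)=C/OC | intermediate
9 | rac-4-[(Z)-1,2-dimethoxyethenyl]-3-ethoxy-4-methylcyclobut-2-en-1-one | O=C1C=C(OCC)C1(C)/C(OC)=C/OC | intermediate
10 | (3E,5Z)-3-ethoxy-5,6-dimethoxy-4-methylhexa-1,3,5-trien-1-one (dienylketene) | O=C=C/C(OCC)=C(C)\C(OC)=C\OC | intermediate
11 | rac-3-ethoxy-5,6-dimethoxy-4-methylcyclohexa-2,4-dien-1-one | O=C1C=C(OCC)C(C)=C(OC)C1OC | intermediate
12 | 5-ethoxy-2,3-dimethoxy-4-methylphenol | Oc1cc(OCC)c(C)c(OC)c1OC | intermediate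
13 | 5-ethoxy-2,3-dimethoxy-4-methylphenyl trifluoromethanesulfonate | CCOc1cc(OS(=O)(=O)C(F)(F)F)c(OC)c(OC)c1C | intermediate
14 | 4-methylpent-3-enoic acid | CC(C)=CCC(=O)O | starting material
15 | N-methoxy-N,4-dimethylpent-3-enamide | CON(C)C(=O)CC=C(C)C | intermediate
16 | trimethylsilylacetylene | C#C[Si](C)(C)C | starting material
17 | lithium (trimethylsilyl)acetylide | [Li]C#C[Si](C)(C)C | intermediate
18 | 6-methyl-1-(trimethylsilyl)hept-5-en-1-yn-3-one | C[Si](C)(C)C#CC(=O)CC=C(C)C | intermediate
19 | (S)-6-methyl-1-(trimethylsilyl)hept-5-en-1-yn-3-ol | C[Si](C)(C)C#C[C@H](CC=C(C)C)O | intermediate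
20 | (S)-6-methylhept-5-en-1-yn-3-ol | C#C[C@H](CC=C(C)C)O | intermediate
21 | (S)-6-methyl-2-(tributylstannyl)hepta-1,5-dien-3-ol | C=C([Sn](CCCC)(CCCC)CCCC)[C@H](CC=C(C)C)O | intermediate
22 | (S)-2-(5-ethoxy-2,3-dimethoxy-4-methylphenyl)-6-methylhepta-1,5-dien-3-ol | C=C(c1cc(OCC)c(C)c(OC)c1OC)[C@H](CC=C(C)C)O | intermediate
23 | angelic acid, (Z)-2-methylbut-2-enoic acid | C/C=C(/C)C(=O)O | starting material
24 | (Z)-2-methylbut-2-enoic 2,4,6-trichlorobenzoic anhydride | C/C=C(/C)C(=O)OC(=O)c1c(Cl)cc(Cl)cc1Cl | intermediate
25 | (S)-2-(5-ethoxy-2,3-dimethoxy-4-methylphenyl)-6-methylhepta-1,5-dien-3-yl (Z)-2-methylbut-2-enoate | C=C(c1cc(OCC)c(C)c(OC)c1OC)[C@H](CC=C(C)C)OC(=O)/C(C)=C\C | intermediate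
26 | (S)-2-(5-methoxy-4-methyl-3,6-dioxocyclohexa-1,4-dien-1-yl)-6-methylhepta-1,5-dien-3-yl (Z)-2-methylbut-2-enoate | C=C(C1=CC(=O)C(C)=C(OC)C1=O)[C@H](CC=C(C)C)OC(=O)/C(C)=C\C | target

Total step count: 13. Longest linear sequence: 8 steps (steps 1–5, then 11–13). The branch through steps 6–10, then 11–13, is equally long.

Steps most likely to fail

Step 4. Three things may go wrong:
- The ynol ether may fragment by retro-ene loss of ethylene before the cyclobutenone has opened.
- The vinylketene may acylate the phenol as it forms.
- The second ring opening may stall.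

The fallback sets out from 6 and comes back to the route at 9, and through it at 12. It splits the cascade into discrete operations and uses an alkene ketenophile at the oxidation level of the alkyne. Compound 6 is heated with 1,1-diethoxyethene, which has no low-temperature fragmentation channel, and the [2+2] cycloaddition with the vinylketene should give rac-2-[(Z)-1,2-dimethoxyethenyl]-3,3-diethoxy-2-methylcyclobutan-1-one F1. Elimination of ethanol over basic Al2O3 then gives 9 as an isolated compound. Thermolysis of 9 alone in toluene, with neither ketenophile nor vinylketene present, should give 12.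

Step 10. Tin may go to the terminal alkyne carbon, because a free hydroxyl group directs less strongly than an ester or acetal. The hindered stannane may also suffer protodestannylation in the following coupling. The fallback sets out from 13 and 20 and comes back at 22, and it reverses the polarity of the aryl–alkenyl union.
- Miyaura borylation of 13 (B2pin2, PdCl2(dppf), KOAc, dioxane, 80 °C) should give 2-(5-ethoxy-2,3-dimethoxy-4-methylphenyl)-4,4,5,5-tetramethyl-1,3,2-dioxaborolane F2.
- Haloboration of 20 with B-iodo-9-BBN adds only to terminal alkynes and places iodine on the internal carbon. Protonolysis with AcOH should then give (S)-2-iodo-6-methylhepta-1,5-dien-3-ol F3.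
- Suzuki–Miyaura coupling of the two (PdCl2(dppf), K3PO4, THF/H2O, 50 °C) should give 22.

Step 13. The one-electron oxidation may spill over to the side chain in several ways:
- Capture of the arene radical cation by the prenyl double bond or by nitrate.
- Acid-induced ionisation of the allylic ester.
- Oxidative dimerisation at the free ring position.

The fallback sets out from 25 and comes back at 26, and it replaces the chemical oxidant by a potential-controlled two-electron process. Anodic oxidation in buffered methanol (undivided cell, carbon anode, LiClO4, 2,6-lutidine, 0 °C) should give the quinone bisketal (S)-2-(3-ethoxy-3,5,6,6-tetramethoxy-4-methylcyclohexa-1,4-dien-1-yl)-6-methylhepta-1,5-dien-3-yl (Z)-2-methylbut-2-enoate F4 as a mixture of epimers at the mixed ketal carbon. Mild hydrolysis (dilute aqueous AcOH, THF, 0 °C to rt) then removes both ketals to give 26.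

Further compounds
F1 | step 4 | rac-2-[(Z)-1,2-dimethoxyethenyl]-3,3-diethoxy-2-methylcyclobutan-1-one | O=C1CC(OCC)(OCC)C1(C)/C(OC)=C/OC
F2 | step 10 | 2-(5-ethoxy-2,3-dimethoxy-4-methylphenyl)-4,4,5,5-tetramethyl-1,3,2-dioxaborolane | CCOc1cc(B2OC(C)(C)C(C)(C)O2)c(OC)c(OC)c1C
F3 | step 10 | (S)-2-iodo-6-methylhepta-1,5-dien-3-ol | C=C(I)[C@H](CC=C(C)C)O
F4 | step 13 | (S)-2-(3-ethoxy-3,5,6,6-tetramethoxy-4-methylcyclohexa-1,4-dien-1-yl)-6-methylhepta-1,5-dien-3-yl (Z)-2-methylbut-2-enoate | C=C(C1=CC(OC)(OCC)C(C)=C(OC)C1(OC)OC)[C@H](CC=C(C)C)OC(=O)/C(C)=C\C
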